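The epsilon run ends at 50.0 min with 65% starting complex and 9% complex with two exchanged, and from 15.0 min on its starting complex moves by 4 percentage points, against a scatter of 1.5 points.

common to all: starting complex 2.3 M (in portions, 4); incoming ligand 2.07 M

|  | protic impurity | remark | time |
|---|---|---|---|
| epsilon | 0.12 M | run made earlier; portions every 1.0 min |  |
| gamma | 0.46 M | run made earlier; portions every 1.0 min |  |
| flask | 0.230 M | the portions of starting complex follow each other after 1.0 min, the first at the start | 50 min |

| run | time / min | starting complex / % | complex with two exchanged / % |
|---|---|---|---|
| epsilon | 2.50 | 67 | 0 |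
| epsilon | 8.00 | 71 | 5 |
| epsilon | 15.0 | 68 | 11 |
| epsilon | 20.0 | 67 | 9 |
| epsilon | 30.0 | 66 | 10 |
| epsilon | 40.0 | 64 | 11 |
| epsilon | 50.0 | 65 | 9 |
| gamma | 4.00 | 88 | 3 |
| gamma | 6.00 | 78 | 4 |
| gamma | 10.0 | 71 | 7 |
| gamma | 15.0 | 70 | 7 |
| gamma | 20.0 | 70 | 7 |
| gamma | 30.0 | 70 | 8 |
| gamma | 50.0 | 67 | 8 |

(standard deviation of a reading: 1.5 percentage points)

- the reaction counts as stopped when no species that holds the starting complex changes by six tenths of a point or more over the second half of the time

1. which holds at 50 min: what has brought the reaction to rest, or that it has not come to rest (the incoming ligand has run out first / all of the starting complex has reacted / forward and back rates have come level / it is still moving)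
2. share of the starting complex used up at 50 min
3. complex with two exchanged at 50 min, in percent of the starting complex charged

Two amounts matter: c(leaving ligand) and c(incoming ligand). Take the gap in the epsilon balance as complex with one exchanged, 26.0%. Each exchange frees one leaving ligand, so c(leaving ligand) is 1.01 M. If each protic impurity takes one incoming ligand, c(incoming ligand) is 0.938 M.

The first exchange runs forward as c(starting complex)·c(incoming ligand) and back as c(complex with one exchanged)·c(leaving ligand). The back rate starts at zero and gains on the forward rate as leaving ligand builds up. The two level when the exchange quotient, c(complex with one exchanged)/c(starting complex) times c(leaving ligand)/c(incoming ligand), reaches a constant.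

Epsilon reads 0.432. Gamma, with 25.0% and 0.943 M, reads 0.528. Their mean is the exchange quotient at rest as read from these runs, 0.480.

Incoming ligand is the limiting reagent by the charges, 2.07 M against 2.3 M of starting complex. Putting the epsilon composition into this flask still leaves 0.828 M of it, so on this reckoning it has not run out, and the composition gives a quotient of 0.489, between the two readings. My reckoning for this flask is therefore level rates, about 35.0% used up and about 9% complex with two exchanged.

The forecast says forward and back rates have come level, 34% and 9.3%: “this looks like a reversible exchange reaching equilibrium”. The flask gives forward and back rates have come level, 34.6% and 8.51%.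

    starting complex → decomposition product (k = 3.70 × 10⁻⁷ /s)
    complex with one exchanged + incoming ligand ⇌ leaving ligand + complex with two exchanged (K = 0.380, k = 8.70 × 10⁻⁴ /M/s)
    starting complex + incoming ligand ⇌ leaving ligand + complex with one exchanged (K = 0.460, k = 6.10 × 10⁻⁴ /M/s)
    protic impurity + incoming ligand → quenched reagent (k = 0.00180 /M/s)

In this flask the quotient climbs from 0.0177 at 3.00 min to 0.460 at 50.0 min, beside 0.480. Without the back step of the first exchange, conversion goes from 34.6% to 66.0%, the largest single effect. In the neighbour flask, 0.83 M incoming ligand leaves 0.600 M if the full impurity charge is counted as taking its share. With 0.480 and the second exchange neglected, that gives 17.9% used up, and the computed neighbour gives 17.9%.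

The data were computed for an exercise, noise included.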